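**Retrosynthetic overview**

- Feature: the chain on C6 of ring A (C6–CH2–CH2–C(CH3)2–OH, next to O5) and the carbon bridge of pyran ring D (C5'–CH=CH–C(CH3)2–O4' on ring B) are each three carbons running from an arene carbon to an oxygenated gem-dimethyl carbon, with a phenolic oxygen on the neighbouring arene carbon. Each is therefore a six-membered aryl lactone that has taken up two methyl nucleophiles, and the O5/O1/O8 oxygens of ring A correspond to the lactone oxygen, 7-OH and 6-OH of esculetin.
- Last disconnections: the target ⇒ its 8,2'-bis-MOM ether ⇒ bis-lactone isoflavone + MeMgBr (four C–CH3 bonds at the two lactone carbonyls, ring D closed at the O4'–CMe2 bond).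
- Fragments: the bis-lactone isoflavone ⇒ C3–C1' Suzuki coupling of a lactone-fused 3-iodochromone (from esculetin) with a coumarin boronate (from 4-bromoresorcinol and malic acid).
- Ring order: rings A and B are bought as arenes; the ring-A lactone comes with esculetin and is saturated in step 3; ring C is closed in step 7; the ring-B lactone is made in step 8; ring D arises in step 12, when that lactone is opened and re-closed, while the ring-A lactone is opened for good.

Key step: step 12

Remark: isoflavone numbering (O1, C2 to C8a, primed positions on ring B) is used for the target and the chromone-containing compounds; coumarin numbering is used for the earlier intermediates.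
Remark: the target has no stereocentre; malic acid is taken as the racemate because its stereocentre is destroyed in step 8.
Remark: a Friedel–Crafts or Fries acetylation at C8 would not spare the MOM ether and the aryl lactone, so the acetyl group is brought in by iodination and Stille coupling (steps 4 and 5).

**Route**

Step 1
Reactants: 1 esculetin
Product: 2 7-(benzyloxy)-6-hydroxycoumarin
Conditions: BnBr (1.05 equiv), KHCO3, DMF, 40 °C
Reagents that add atoms: benzyl bromide BrCc1ccccc1
Why: Williamson etherification of the monophenoxide, in which 7-OH, conjugated with the lactone carbonyl through C4a and C3=C4, is the more acidic hydroxyl and should be ionised and benzylated by the weak base in preference to 6-OH.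

Step 2
Reactants: 2 7-(benzyloxy)-6-hydroxycoumarin
Product: 3 7-(benzyloxy)-6-(methoxymethoxy)coumarin
Conditions: MOMCl, iPr2NEt, CH2Cl2, 0 °C to rt
Reagents that add atoms: chloromethyl methyl ether COCCl
Why: MOM ether formation at the one remaining phenol by O-alkylation with the chloromethyl ether, under conditions that leave the lactone and the benzyl ether untouched.

Step 3
Reactants: 3 7-(benzyloxy)-6-(methoxymethoxy)coumarin
Product: 5 7-hydroxy-6-(methoxymethoxy)-3,4-dihydrocoumarin, via 7-hydroxy-6-(methoxymethoxy)coumarin 4 (not isolated)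
Conditions: H2 (4 atm), 10% Pd/C, EtOAc, 40 °C
Reagents that add atoms: none
Why: Catalytic hydrogenation should first cleave the benzyl ether by hydrogenolysis and then saturate the C3=C4 bond of the lactone, while the MOM acetal and the aryl lactone survive in the neutral aprotic medium.

Step 4
Reactants: 5 7-hydroxy-6-(methoxymethoxy)-3,4-dihydrocoumarin
Product: 6 7-hydroxy-8-iodo-6-(methoxymethoxy)-3,4-dihydrocoumarin
Conditions: NIS (1.05 equiv), MeCN, 0 °C to rt, dark
Reagents that add atoms: N-iodosuccinimide O=C1CCC(=O)N1I
Why: Electrophilic aromatic iodination directed by the free 7-OH, for which C8 is the only open ortho or para position (C6 and C4a are substituted), whereas C5 is activated only by the weaker OMOM donor.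

Step 5
Reactants: 6 7-hydroxy-8-iodo-6-(methoxymethoxy)-3,4-dihydrocoumarin
Product: 8 8-acetyl-7-hydroxy-6-(methoxymethoxy)-3,4-dihydrocoumarin, via 8-(1-ethoxyvinyl) enol ether 7 (not isolated)
Conditions: tributyl(1-ethoxyvinyl)stannane (1.3 equiv), PdCl2(PPh3)2 (5 mol %), toluene, 100 °C; then 1 M aq HCl, THF, rt
Reagents that add atoms: tributyl(1-ethoxyvinyl)stannane CCOC(=C)[Sn](CCCC)(CCCC)CCCC; water O
Why: Stille coupling of the aryl iodide with an acetyl-anion equivalent under neutral conditions, followed by enol ether hydrolysis, which in cold dilute acid is far faster than cleavage of the MOM acetal.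

Step 6
Reactants: 8 8-acetyl-7-hydroxy-6-(methoxymethoxy)-3,4-dihydrocoumarin
Product: 9 8-[(E)-3-(dimethylamino)prop-2-enoyl]-7-hydroxy-6-(methoxymethoxy)-3,4-dihydrocoumarin
Conditions: DMF-DMA (1.3 equiv), toluene, 4 Å MS, 75 °C
Reagents that add atoms: N,N-dimethylformamide dimethyl acetal COC(OC)N(C)C
Why: Enaminone formation by condensation of the amide acetal with the methyl group of the chelated ortho-hydroxyaryl ketone, which reacts well before the lactone CH2 at this temperature, while the sieves take up the methanol that could otherwise open the aryl lactone.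

Step 7
Reactants: 9 8-[(E)-3-(dimethylamino)prop-2-enoyl]-7-hydroxy-6-(methoxymethoxy)-3,4-dihydrocoumarin
Product: 10 9-iodo-6-(methoxymethoxy)-3,4-dihydro-2H,10H-pyrano[2,3-f]chromene-2,10-dione (3-iodo-8-(methoxymethoxy)chromone carrying the lactone ring O5–CO–CH2–CH2–C6)
Conditions: I2 (1.5 equiv), CHCl3, rt; aq Na2S2O3 work-up
Reagents that add atoms: iodine [I][I]
Why: Iodine-mediated cyclisation of an ortho-hydroxyaryl enaminone, in which α-iodination gives an iminium ion, the only free hydroxyl (7-OH) adds to its carbon in the 6-endo sense and dimethylamine is lost, so that ring C should close in a single orientation as the 3-iodochromone.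

Step 8
Reactants: 11 4-bromoresorcinol; 12 malic acid
Product: 14 6-bromo-7-hydroxycoumarin, via formylacetic acid 13 (not isolated)
Conditions: conc. H2SO4, 100 °C; then ice-water
Reagents that add atoms: none
Why: von Pechmann condensation, in which malic acid loses CO and water in sulfuric acid to give formylacetic acid, which attacks the resorcinol at C6 (para to one hydroxyl, ortho to the other, C4 being blocked by bromine) and lactonises onto the neighbouring hydroxyl.

Step 9
Reactants: 14 6-bromo-7-hydroxycoumarin
Product: 15 6-bromo-7-(methoxymethoxy)coumarin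
Conditions: MOMCl, iPr2NEt, DMF, 0 °C to rt
Reagents that add atoms: chloromethyl methyl ether COCCl
Why: MOM ether formation at the only hydroxyl, needed so that the later O2' cannot become a phenoxide conjugated with the lactone carbonyl in step 12.

Step 10
Reactants: 15 6-bromo-7-(methoxymethoxy)coumarin
Product: 16 7-(methoxymethoxy)-6-(4,4,5,5-tetramethyl-1,3,2-dioxaborolan-2-yl)coumarin
Conditions: B2pin2 (1.2 equiv), Pd(dppf)Cl2 (5 mol %), KOAc, 1,4-dioxane, 90 °C
Reagents that add atoms: bis(pinacolato)diboron CC1(C)OB(OC1(C)C)B1OC(C)(C)C(C)(C)O1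
Why: Miyaura borylation of the aryl bromide, with acetate too weak a base to open the coumarin or to promote Suzuki homocoupling.

Step 11
Reactants: 10 9-iodo-6-(methoxymethoxy)-3,4-dihydro-2H,10H-pyrano[2,3-f]chromene-2,10-dione; 16 7-(methoxymethoxy)-6-(4,4,5,5-tetramethyl-1,3,2-dioxaborolan-2-yl)coumarin
Product: 17 bis-lactone isoflavone 6-(methoxymethoxy)-9-[7-(methoxymethoxy)-2-oxo-2H-chromen-6-yl]-3,4-dihydro-2H,10H-pyrano[2,3-f]chromene-2,10-dione
Conditions: Pd(dppf)Cl2 (5 mol %), CsF (3 equiv), 1,4-dioxane, 90 °C
Reagents that add atoms: none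
Why: Suzuki–Miyaura coupling at C3 of a 3-iodochromone, the standard isoflavone construction, run with anhydrous fluoride so that no hydroxide or carbonate is present to open the aryl lactone or ring C.

Step 12
Reactants: 17 bis-lactone isoflavone; 18 methylmagnesium bromide
Product: 21 5-hydroxy-6-(3-hydroxy-3-methylbutyl)-8-(methoxymethoxy)-3-[7-(methoxymethoxy)-2,2-dimethyl-2H-chromen-6-yl]chromen-4-one, via ring-opened Z-allylic carbinol 19 (not isolated), via ortho-quinone methide 20 (not isolated)
Conditions: LaCl3·2LiCl (3 equiv), MeMgBr (2.5 equiv), THF, −78 °C; then MeMgBr (4 equiv), −20 to 0 °C; sat. aq NH4Cl; then PPTS (cat.), CH2Cl2, rt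
Reagents that add atoms: methylmagnesium bromide C[Mg]Br
Why: At −78 °C the aryl ester carbonyl of the ring-A lactone, the most electrophilic site, should take up two methyl groups: the first adduct expels the O5 phenoxide to leave a methyl ketone, whose enolisation the oxophilic lanthanum salt holds back, and the second addition gives the tertiary alkoxide, while the O5 phenoxide, now chelated to the C4 carbonyl, turns ring C into an electron-rich vinylogous carboxylate that should no longer accept a nucleophile at C2 or C4. On warming, the coumarin carbonyl of ring B should react in the same 1,2-sense with loss of the O4' phenoxide to give the (Z)-allylic tertiary alkoxide, four C–CH3 bonds being formed in all; the closest known reaction is the double Grignard addition to aryl lactones that converts coumarins into 2,2-dimethyl-2H-chromenes and dihydrocoumarins into 2-(3-hydroxy-3-methylbutyl)phenols, used here on both lactone types in one molecule. After the quench, PPTS should ionise the (Z)-allylic carbinol of 19 with help from O4' to the ortho-quinone methide 20, and ring D then closes by oxa-6π electrocyclisation, which forms the O4'–CMe2 bond; the carbinol on ring A, lacking the alkene, cannot form a quinone methide under these conditions and remains an open chain, so it is the hydrogenation of step 3 that fixes ring A as the chain and ring B as the chromene. No stereocentre is created, and the Z alkene required for ring closure is inherited from the coumarin ring. The step needs chemoselectivity for the two lactone carbonyls over C2 and C4 of ring C and carbonyl addition over conjugate addition at C4 of the coumarin; this should be secured by the good aryloxide leaving groups, the staged temperature, LaCl3·2LiCl and the O5 phenoxide generated by the first ring opening, while the MOM group keeps O2' from becoming a phenoxide that would deactivate the coumarin carbonyl.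

Step 13
Reactants: 21 5-hydroxy-6-(3-hydroxy-3-methylbutyl)-8-(methoxymethoxy)-3-[7-(methoxymethoxy)-2,2-dimethyl-2H-chromen-6-yl]chromen-4-one
Product: 22 5,8-dihydroxy-3-(7-hydroxy-2,2-dimethyl-2H-chromen-6-yl)-6-(3-hydroxy-3-methylbutyl)chromen-4-one
Conditions: HCl (about 0.5 M) in degassed MeOH, rt, argon
Reagents that add atoms: none
Why: Acid-catalysed acetal exchange should transfer both MOM groups to methanol as dimethoxymethane at room temperature, where the non-allylic tertiary carbinol and the chromene are expected to survive, and argon protects the freed 5,8-hydroquinone from air oxidation.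

**Compound list**

1 | esculetin (6,7-dihydroxycoumarin) | O=c1ccc2cc(O)c(O)cc2o1 | starting material
2 | 7-(benzyloxy)-6-hydroxycoumarin | O=c1ccc2cc(O)c(OCc3ccccc3)cc2o1 | intermediate
3 | 7-(benzyloxy)-6-(methoxymethoxy)coumarin | O=c1ccc2cc(OCOC)c(OCc3ccccc3)cc2o1 | intermediate
4 | 7-hydroxy-6-(methoxymethoxy)coumarin (not isolated) | O=c1ccc2cc(OCOC)c(O)cc2o1 | intermediate
5 | 7-hydroxy-6-(methoxymethoxy)-3,4-dihydrocoumarin | O=C1CCc2cc(OCOC)c(O)cc2O1 | intermediate
6 | 7-hydroxy-8-iodo-6-(methoxymethoxy)-3,4-dihydrocoumarin | O=C1CCc2cc(OCOC)c(O)c(I)c2O1 | intermediate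
7 | 8-(1-ethoxyvinyl)-7-hydroxy-6-(methoxymethoxy)-3,4-dihydrocoumarin (not isolated) | O=C1CCc2cc(OCOC)c(O)c(C(=C)OCC)c2O1 | intermediate
8 | 8-acetyl-7-hydroxy-6-(methoxymethoxy)-3,4-dihydrocoumarin | O=C1CCc2cc(OCOC)c(O)c(C(C)=O)c2O1 | intermediate
9 | 8-[(E)-3-(dimethylamino)prop-2-enoyl]-7-hydroxy-6-(methoxymethoxy)-3,4-dihydrocoumarin | O=C1CCc2cc(OCOC)c(O)c(C(=O)/C=C/N(C)C)c2O1 | intermediate
10 | 9-iodo-6-(methoxymethoxy)-3,4-dihydro-2H,10H-pyrano[2,3-f]chromene-2,10-dione (lactone-fused 3-iodochromone) | O=C1CCc2cc(OCOC)c3occ(I)c(=O)c3c2O1 | intermediate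
11 | 4-bromoresorcinol | Oc1ccc(Br)c(O)c1 | starting material
12 | malic acid (racemic) | OC(CC(=O)O)C(=O)O | starting material
13 | formylacetic acid (3-oxopropanoic acid; not isolated) | O=CCC(=O)O | intermediate
14 | 6-bromo-7-hydroxycoumarin | O=c1ccc2cc(Br)c(O)cc2o1 | intermediate
15 | 6-bromo-7-(methoxymethoxy)coumarin | O=c1ccc2cc(Br)c(OCOC)cc2o1 | intermediate
16 | 7-(methoxymethoxy)-6-(4,4,5,5-tetramethyl-1,3,2-dioxaborolan-2-yl)coumarin | CC1(C)OB(c2cc3ccc(=O)oc3cc2OCOC)OC1(C)C | intermediate
17 | bis-lactone isoflavone, 8,2'-di-O-MOM (ring-A lactone O5–CO–CH2–CH2–C6; ring-B coumarin lactone O4'–CO–CH=CH–C5') | O=C1CCc2cc(OCOC)c3occ(-c4cc5ccc(=O)oc5cc4OCOC)c(=O)c3c2O1 | intermediate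
18 | methylmagnesium bromide | C[Mg]Br | starting material
19 | 5-hydroxy-3-{4-hydroxy-5-[(Z)-3-hydroxy-3-methylbut-1-enyl]-2-(methoxymethoxy)phenyl}-6-(3-hydroxy-3-methylbutyl)-8-(methoxymethoxy)chromen-4-one (not isolated) | CC(C)(O)CCc1cc(OCOC)c2occ(-c3cc(/C=C\C(C)(C)O)c(O)cc3OCOC)c(=O)c2c1O | intermediate
20 | ortho-quinone methide of ring B (C4'=O, C5'=CH–CH=CMe2; not isolated) | CC(C)=C/C=C1/C=C(c2coc3c(OCOC)cc(CCC(C)(C)O)c(O)c3c2=O)C(OCOC)=CC1=O | intermediate
21 | 8,2'-bis(methoxymethyl) ether of the target: 5-hydroxy-6-(3-hydroxy-3-methylbutyl)-8-(methoxymethoxy)-3-[7-(methoxymethoxy)-2,2-dimethyl-2H-chromen-6-yl]chromen-4-one | CC(C)(O)CCc1cc(OCOC)c2occ(-c3cc4c(cc3OCOC)OC(C)(C)C=C4)c(=O)c2c1O | intermediate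
22 | 5,8-dihydroxy-3-(7-hydroxy-2,2-dimethyl-2H-chromen-6-yl)-6-(3-hydroxy-3-methylbutyl)chromen-4-one | CC(C)(O)CCc1cc(O)c2occ(-c3cc4c(cc3O)OC(C)(C)C=C4)c(=O)c2c1O | target

**Step count**

Total step count: 13. Longest linear sequence: 10 steps (steps 1 to 7, then 11, 12 and 13).

**Steps most likely to fail**

Step 12. What may go wrong is methyl transfer to C2 or C4 of ring C, or conjugate addition at C4 of the coumarin, competing with the slower opening of the second lactone; enolisation of the intermediate methyl ketones could also stop the additions halfway. The fallback opens the two lactones separately, the coumarin one before any chromone exists. It sets out from 15: double methyl addition (MeMgBr, LaCl3·2LiCl, THF, 0 °C; the aryl bromide is inert) and PPTS-induced ring closure would give 6-bromo-7-(methoxymethoxy)-2,2-dimethyl-2H-chromene F1. Miyaura borylation as in step 10 would give the chromene boronate F2, and Suzuki coupling with 10 under the conditions of step 11 would give the chromene-bearing mono-lactone isoflavone F3. Treating F3 with MeMgBr (2.5 equiv) and LaCl3·2LiCl at −78 °C, where only the activated aryl ester should react, would open the ring-A lactone and come back to the route at 21.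

Step 11. What may go wrong is fluoride- or base-induced opening of the aryl lactone or of ring C, together with protodeboronation of the ortho-alkoxy boronate, outrunning transmetalation. The fallback is a base-free Stille coupling. It sets out from 15: stannylation with hexamethylditin (Pd(PPh3)4, toluene, 100 °C) would give 7-(methoxymethoxy)-6-(trimethylstannyl)coumarin F4, which would be coupled with 10 (Pd(PPh3)4, CuI, DMF, 60 °C) to come back at 17.

Step 13. What may go wrong is acid-promoted addition of methanol to the electron-rich chromene or its dimerisation, ionisation of the tertiary carbinol with closure onto O5 to a chroman, and air oxidation of the freed 5,8-hydroquinone. The fallback moves the acid treatment to a stage where neither the chromene nor the carbinol exists and carries silyl ethers through the methyl addition. It sets out from 17: MOM cleavage with 4 M HCl in 1,4-dioxane at rt would give the 8,2'-dihydroxy bis-lactone F5, and silylation (TBSOTf, 2,6-lutidine, CH2Cl2, 0 °C) the bis-TBS bis-lactone F6. The methyl addition and ring closure under the conditions of step 12 would give the 8,2'-bis-TBS ether F7 of the target, and TBAF buffered with AcOH (THF, 0 °C, argon) would then release 22 without acid.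

**Further compounds**

F1 | step 12 | 6-bromo-7-(methoxymethoxy)-2,2-dimethyl-2H-chromene | CC1(C)C=Cc2cc(Br)c(OCOC)cc2O1
F2 | step 12 | 7-(methoxymethoxy)-2,2-dimethyl-6-(4,4,5,5-tetramethyl-1,3,2-dioxaborolan-2-yl)-2H-chromene | CC1(C)C=Cc2cc(B3OC(C)(C)C(C)(C)O3)c(OCOC)cc2O1
F3 | step 12 | chromene-bearing mono-lactone isoflavone, 8,2'-di-O-MOM | O=C1CCc2cc(OCOC)c3occ(-c4cc5c(cc4OCOC)OC(C)(C)C=C5)c(=O)c3c2O1
F4 | step 11 | 7-(methoxymethoxy)-6-(trimethylstannyl)coumarin | C[Sn](C)(C)c1cc2ccc(=O)oc2cc1OCOC
F5 | step 13 | 8,2'-dihydroxy bis-lactone isoflavone | O=C1CCc2cc(O)c3occ(-c4cc5ccc(=O)oc5cc4O)c(=O)c3c2O1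
F6 | step 13 | 8,2'-bis-O-TBS bis-lactone isoflavone | O=C1CCc2cc(O[Si](C)(C)C(C)(C)C)c3occ(-c4cc5ccc(=O)oc5cc4O[Si](C)(C)C(C)(C)C)c(=O)c3c2O1
F7 | step 13 | 8,2'-bis-O-TBS ether of the target | CC(C)(O)CCc1cc(O[Si](C)(C)C(C)(C)C)c2occ(-c3cc4c(cc3O[Si](C)(C)C(C)(C)C)OC(C)(C)C=C4)c(=O)c2c1O
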